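The flask holds 20 µM of X against 19 µM of J, and J turns X into Z, so the X still working (free or as L or Q) is the charge less the J lost.

| flask | G | D | X | J | remark |
|---|---|---|---|---|---|
| Tuesday's | 0.20 M | 0.095 M | 20 µM | 19 µM | run made earlier |
| Sunday's | 0.20 M | 0.38 M | 20 µM | 19 µM | run made earlier |
| Thursday's | 0.20 M | 0.19 M | 40 µM | 19 µM | run made earlier |
| flask | 0.20 M | 0.190 M | 20 µM | 19 µM |  |

- Tuesday's (time / h: E / %, G / %): 10.0: 4.0, 95.8; 20.0: 8.3, 92.1; 30.0: 13.2, 89.3; 40.0: 11.3, 87.9
- Sunday's (time / h: E / %, G / %): 5.00: 4.0, 96.9; 15.0: 9.1, 91.4; 25.0: 15.1, 83.5; 40.0: 20.5, 78.3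
- Thursday's (time / h: E / %, G / %): 5.00: 6.8, 92.8; 15.0: 18.2, 80.6; 25.0: 26.5, 73.6; 40.0: 42.1, 60.2

(each reading ± 1 percentage point)

- candidate steps: Q -> X + E; G + X <-> L; X + J -> Z; D + L <-> Q

- apparent order in X when 10% of the G are converted (percent change of the rate of making E for one percent more X charged)
- factor on the rate of making E when 10% of the G are converted if D is charged twice over

J is lost at a rate proportional to [J][X], while E is made at a rate proportional to [Q]. The ratio [X]/[Q] follows [G] and [D], not the charge of X. Dividing the two rates and integrating, with that ratio held constant, gives [J] = charge × exp(−s·c), where c is the fraction of G converted and s is the fall of ln[J] per unit of c.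

In Tuesday's and Sunday's runs the charge of X exceeds that of J by 1.00 µM, so the rate of conversion falls nearly as [J] does, and s is read from the early and late rates. Taking c as the mean of E and the G missing, Tuesday's rate up to 10.0 h against its rate from 20.0 h to 40.0 h reads 10.5. Sunday's rate up to 15.0 h against its rate from 25.0 h to 40.0 h reads 3.66. Both readings carry the scatter.

The flask's [D] is the geometric mean of those two charges, so, with ln s taken as straight in ln[D], the same mean of the readings gives 6.19, the poison number, an estimate of s for this flask.

At 10% conversion this reckoning has the flask down by 8.77 µM of J, a loss in which the charge of X does not enter. The rate goes as charge less loss, so this reckoning puts the order at charge over working X, 1.78. Twice the [D] is Sunday's charge, where s reads smaller than in the flask. With Sunday's rate per X up to 5.00 h reading 1.01 of Thursday's, this reckoning puts the factor at 1.28.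

The forecast, holding that “J slowly kills X”, gives 1.4 (1.15 to 1.75), lower than this reckoning, and 1.35 (1.1 to 1.65).

The flask gives an order of 1.8 and a factor of 1.29, with 10% reached at 17.3 h.

    Q → X + E (k = 90.0 /h)
    G + X ⇌ L (K = 12.0 /M, k = 20000 /M/h)
    X + J → Z (k = 42000 /M/h)
    D + L ⇌ Q (K = 200 /M, k = 7400 /M/h)

At 20.0 h the flask holds E at 11.1%, J at 50.2% of its charge and Z at 47.3% of the catalyst. Thursday's run was charged with the same [D] and 40 µM of X. From c of 3.50% to 33.7% the poison number puts Thursday's rate at 0.644 of its early value, and Thursday's readings show 0.690.

Readings and results stem from a simulated flask with made-up constants.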